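Opening ring B (C5–C10, labdane numbering) at the C9–C10 bond leads back to monocycle 12: a ring A cyclohexene with a tetrasubstituted C5=C10 bond, the C2 acetate, and an (E)-C8=C9 alkene in the chain on C5. The key step is a proton-initiated cation–olefin closure that forms ring B, creates C5, C9 and C10 and the C7=C8 bond, and gives the target directly. It exploits the C2 acetate of ring A, held equatorial by the C4 and C10 methyl groups, as the only stereochemical relay. Ring A comes from ketoisophorone, the chain from (S)-citronellol; a B-alkyl Suzuki coupling joins them.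

Key step: step 8

Remark (numbering): labdane numbering is used throughout: ring A = C1–C5 and C10; ring B = C5–C10; C11–C16 is the chain on C9 (C16 the methyl on C13); C17 is the methyl on C8, C18/C19 those on C4, C20 that on C10.
Remark (assumption): transfer hydrogenation of ketoisophorone is taken to occur at the unhindered carbonyl (flanked by CH= and CH2), the carbonyl that nucleophiles generally prefer.
Remark (descriptors): the acetoxy-bearing ring carbon is R in 2 and 3, S in 4, 5, 12 and 13, and R again in 14 and 15. Only the CIP priorities change; no bond at this carbon is ever made or broken.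

Step 1
Reactants: 1 ketoisophorone (2,6,6-trimethylcyclohex-2-ene-1,4-dione)
Product: 2 (4R)-4-hydroxy-2,6,6-trimethylcyclohex-2-en-1-one
Conditions: RuCl(p-cymene)[(R,R)-TsDPEN] (1 mol%), KOH (cat.), i-PrOH, rt
Reagents that add atoms: none
Why: Noyori-type asymmetric transfer hydrogenation; the Ru–H/N–H catalyst should reduce only the unhindered carbonyl and, with the alkenyl carbon in the place the aryl group takes in the usual model, the (R,R)-ligand is expected to give the (R)-carbinol that becomes C2 (the ligand enantiomer is exchanged if the opposite sense is found).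

Step 2
Reactants: 2 (4R)-4-hydroxy-2,6,6-trimethylcyclohex-2-en-1-one
Product: 3 (1R)-3,5,5-trimethyl-4-oxocyclohex-2-en-1-yl acetate
Conditions: Ac2O, Et3N, DMAP (cat.), CH2Cl2, 0 °C → rt
Reagents that add atoms: acetic anhydride, CC(=O)OC(C)=O
Why: DMAP-catalysed O-acylation installs the C2 acetate of the target at once, so no protecting-group change is needed later; the stereocentre is not involved.

Step 3
Reactants: 3 (1R)-3,5,5-trimethyl-4-oxocyclohex-2-en-1-yl acetate
Product: 5 (1S)-3,5,5-trimethyl-4-{[(trifluoromethyl)sulfonyl]oxy}cyclohex-3-en-1-yl acetate, via lithium enolate 4 (not isolated)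
Conditions: LiBH(s-Bu)3 (1.05 equiv), THF, −78 °C; then PhNTf2, −78 → 0 °C
Reagents that add atoms: N-phenylbis(trifluoromethanesulfonimide), O=S(=O)(N(c1ccccc1)S(=O)(=O)C(F)(F)F)C(F)(F)F
Why: Conjugate hydride reduction followed by O-triflation of the resulting enolate (reductive enolate trapping); the carbonyl is screened by the gem-dimethyl carbon so hydride should add at C1, and the only possible enolate places the triflate on C5 of the tetrasubstituted C5=C10 bond, with no new stereocentre.

Step 4
Reactants: 6 (S)-citronellol ((3S)-3,7-dimethyloct-6-en-1-ol)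
Product: 7 (3S)-3,7-dimethyloct-6-en-1-yl acetate
Conditions: Ac2O, pyridine, DMAP (cat.), CH2Cl2, rt
Reagents that add atoms: acetic anhydride, CC(=O)OC(C)=O
Why: O-Acylation gives the C15 acetate of the target; the C13 stereocentre comes unchanged from the chiral pool.

Step 5
Reactants: 7 (3S)-3,7-dimethyloct-6-en-1-yl acetate
Product: 9 (3S,6E)-3,7-dimethyl-8-oxooct-6-en-1-yl acetate, via allylic alcohol 8 (not isolated)
Conditions: SeO2 (0.3 equiv), t-BuOOH (2 equiv), salicylic acid (cat.), CH2Cl2, rt; crude material then MnO2, CH2Cl2, rt
Reagents that add atoms: tert-butyl hydroperoxide, CC(C)(C)OO (terminal source of the new oxygen); selenium dioxide, O=[Se]=O (catalytic oxygen carrier)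
Why: Riley allylic oxidation (ene reaction then [2,3]-sigmatropic shift) is selective for the (E)-methyl of a trisubstituted alkene and MnO2 oxidises only the allylic alcohol, so the E geometry of the future C8=C9 bond is fixed here.

Step 6
Reactants: 9 (3S,6E)-3,7-dimethyl-8-oxooct-6-en-1-yl acetate
Product: 10 (3S,6E)-3,7-dimethylnona-6,8-dien-1-yl acetate
Conditions: Ph3PCH3Br, KOtBu, THF, 0 °C
Reagents that add atoms: methyltriphenylphosphonium bromide, C[P+](c1ccccc1)(c1ccccc1)c1ccccc1.[Br-] (CH2 delivered as its ylide)
Why: Wittig methylenation; the non-stabilised ylide should attack the enal far faster than the acetate, and the trisubstituted alkene geometry is untouched.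

Step 7
Reactants: 10 (3S,6E)-3,7-dimethylnona-6,8-dien-1-yl acetate; 5 (1S)-3,5,5-trimethyl-4-{[(trifluoromethyl)sulfonyl]oxy}cyclohex-3-en-1-yl acetate
Product: 12 (1S)-4-[(3E,7S)-9-acetoxy-3,7-dimethylnon-3-en-1-yl]-3,5,5-trimethylcyclohex-3-en-1-yl acetate, via alkyl-9-BBN adduct 11 (not isolated)
Conditions: 9-BBN-H (1.05 equiv), THF, 0 °C → rt; then 5, Pd(OAc)2 (5 mol%), SPhos (10 mol%), K3PO4, THF/H2O, 50 °C
Reagents that add atoms: none
Why: Anti-Markovnikov hydroboration of the terminal vinyl group of the diene (boron on C6, trisubstituted alkene left alone) followed by B-alkyl Suzuki–Miyaura coupling with the enol triflate forms the C5–C6 bond; alkene geometry and both stereocentres are carried through unchanged.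

Step 8
Reactants: 12 (1S)-4-[(3E,7S)-9-acetoxy-3,7-dimethylnon-3-en-1-yl]-3,5,5-trimethylcyclohex-3-en-1-yl acetate
Product: 15 (2R,5R,9R,10R,13S)-labd-7-ene-2,15-diyl diacetate, via tertiary C10 cation 13 (not isolated), via bicyclic C8 cation 14 (not isolated)
Conditions: FSO3H (5 equiv), 2-nitropropane, −78 °C, 15 min; Et3N quench
Reagents that add atoms: none
Why: Protonation of the tetrasubstituted C5=C10 alkene at C5 gives cation 13, whose C10 is attacked by C9 of the (E)-C8=C9 alkene through a chair–chair transition state to give cation 14, and loss of the axial C7 proton gives the C7=C8 alkene. The closest known reaction type is the superacid-promoted biomimetic cation–olefin cyclisation of beta-monocyclic polyprenoids to trans-fused bicycles, applied here to a new substrate. Ring B closes in the 6-endo-trig mode with respect to the C8=C9 alkene. C5 is set by axial protonation of the half-chair that keeps the C2 acetate pseudo-equatorial (the other half-chair puts it syn-axial to a C4 methyl), so H-5 ends up cis to the acetate; C10 is set by equatorial attack, which makes the C10 methyl axial, anti to H-5 (trans-decalin) and trans to the acetate; C9 is set by the E geometry, which places C11 equatorial and cis to the C10 methyl. The step needs protonation of the ring alkene rather than the chain alkene (the tetrasubstituted alkene is the more basic), a fold with equatorial acetate (an axial acetate would be syn-axial to both the C4 and C10 methyls) and proton loss toward C7 rather than C17 or C9 (kinetic loss of the axial ring proton at −78 °C). The two acetates are the only heteroatom groups and should survive the short exposure at low temperature.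

Compound list
1 | ketoisophorone (2,6,6-trimethylcyclohex-2-ene-1,4-dione) | CC1=CC(=O)CC(C)(C)C1=O | starting material
2 | (4R)-4-hydroxy-2,6,6-trimethylcyclohex-2-en-1-one | CC1=C[C@H](O)CC(C)(C)C1=O | intermediate
3 | (1R)-3,5,5-trimethyl-4-oxocyclohex-2-en-1-yl acetate | CC1=C[C@H](OC(C)=O)CC(C)(C)C1=O | intermediate
4 | lithium (4S)-4-acetoxy-2,6,6-trimethylcyclohex-1-en-1-olate | CC1=C([O-])C(C)(C)C[C@@H](OC(C)=O)C1.[Li+] | intermediate (not isolated)
5 | (1S)-3,5,5-trimethyl-4-{[(trifluoromethyl)sulfonyl]oxy}cyclohex-3-en-1-yl acetate | CC1=C(OS(=O)(=O)C(F)(F)F)C(C)(C)C[C@@H](OC(C)=O)C1 | intermediate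
6 | (S)-citronellol ((3S)-3,7-dimethyloct-6-en-1-ol) | OCC[C@@H](C)CCC=C(C)C | starting material
7 | (3S)-3,7-dimethyloct-6-en-1-yl acetate | CC(=O)OCC[C@@H](C)CCC=C(C)C | intermediate
8 | (3S,6E)-8-hydroxy-3,7-dimethyloct-6-en-1-yl acetate | CC(=O)OCC[C@@H](C)CC/C=C(\C)CO | intermediate (not isolated)
9 | (3S,6E)-3,7-dimethyl-8-oxooct-6-en-1-yl acetate | CC(=O)OCC[C@@H](C)CC/C=C(\C)C=O | intermediate
10 | (3S,6E)-3,7-dimethylnona-6,8-dien-1-yl acetate | CC(=O)OCC[C@@H](C)CC/C=C(\C)C=C | intermediate
11 | (3S,6E)-9-(9-borabicyclo[3.3.1]nonan-9-yl)-3,7-dimethylnon-6-en-1-yl acetate | CC(=O)OCC[C@@H](C)CC/C=C(\C)CCB1C2CCCC1CCC2 | intermediate (not isolated)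
12 | (1S)-4-[(3E,7S)-9-acetoxy-3,7-dimethylnon-3-en-1-yl]-3,5,5-trimethylcyclohex-3-en-1-yl acetate | CC(=O)OCC[C@@H](C)CC/C=C(\C)CCC1=C(C)C[C@H](OC(C)=O)CC1(C)C | intermediate
13 | monocyclic tertiary C10 cation (H on C5 in place, acetate on C2, chain on C5) | CC(=O)OCC[C@@H](C)CC/C=C(\C)CC[C@@H]1C(C)(C)C[C@@H](OC(C)=O)C[C+]1C | intermediate (not isolated)
14 | bicyclic tertiary C8 cation (trans-decalin, ring B closed) | CC(=O)OCC[C@@H](C)CC[C@@H]1[C+](C)CC[C@@H]2C(C)(C)C[C@@H](OC(C)=O)C[C@@]12C | intermediate (not isolated)
15 | (2R,5R,9R,10R,13S)-labd-7-ene-2,15-diyl diacetate (CNP0220683.1) | CC(=O)OCC[C@@H](C)CC[C@@H]1C(C)=CC[C@@H]2C(C)(C)C[C@@H](OC(C)=O)C[C@@]12C | target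

Total step count: 8. Longest linear sequence: 5 steps (steps 4, 5, 6, 7, 8 from (S)-citronellol; the ring A branch, steps 1, 2, 3, 7, 8, is equally long).

Steps most likely to fail

Step 8. What may go wrong: proton loss from cation 14 toward C17 or C9 instead of C7, re-protonation and migration of the new double bond in the superacid, protonation at C10 followed by methyl migration from C4, or a weak stereochemical relay from the C2 acetate. Fallback: the closure would be taken out of the superacid and out of pure substrate control. Monocycle 12 would be treated at −78 °C in CH2Cl2 with a chiral Lewis-acid-assisted Brønsted acid, the SnCl4 complex of a BINOL monobenzyl ether (a known promoter of enantioface-selective protonation in polyprenoid cyclisations), using the enantiomer matched to C2. Partly cyclised material would be completed with CF3CO2H·SnCl4. With no free superacid present, the first-formed C7=C8 alkene should not be re-protonated. The fallback sets out from 12 and comes back at 15; it makes no new compound (entry F0).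

Step 7. What may go wrong: slow oxidative addition and transmetalation at the tetrasubstituted enol triflate flanked by a quaternary carbon, so that triflate hydrolysis, protodeboronation or β-hydride loss from the alkylpalladium species competes. Fallback: the boron "ate" route is replaced by a base-free organozinc (Negishi) coupling. Diene 10 would be hydroborated as before and the borane oxidised with NaBO3·4H2O to (3S,6E)-9-hydroxy-3,7-dimethylnon-6-en-1-yl acetate F1. Iodination (I2, PPh3, imidazole) would give (3S,6E)-9-iodo-3,7-dimethylnon-6-en-1-yl acetate F2, and zinc insertion (Zn dust, LiCl, THF) the ester-tolerant [(3E,7S)-9-acetoxy-3,7-dimethylnon-3-en-1-yl]zinc iodide F3. F3 would be coupled with triflate 5 (PdCl2(dppf), THF/NMP, 50 °C). The fallback sets out from 10 and 5 and comes back at 12.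

Step 3. What may go wrong: attack of the borohydride on the acetate or at the carbonyl, or sluggish O-sulfonylation of the hindered enolate in the presence of the trialkylborane. Fallback: reduction and triflation are separated and run without borohydride or a basic enolate. Enone 3 would undergo ester-tolerant copper hydride conjugate reduction ([(Ph3P)CuH]6 cat., PhSiH3, toluene, then aqueous fluoride work-up) to (1S,3R)-3,5,5-trimethyl-4-oxocyclohexyl acetate F4 (drawn as the cis epimer; the methyl-bearing centre is lost again in the next operation). Electrophilic enol triflation (Tf2O, 2,6-di-tert-butyl-4-methylpyridine, CH2Cl2, 0 °C → rt) can only enolise toward the methyl-bearing carbon. The fallback sets out from 3 and comes back at 5.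

Further compounds
F0 | step 8 | none | none
F1 | step 7 | (3S,6E)-9-hydroxy-3,7-dimethylnon-6-en-1-yl acetate | CC(=O)OCC[C@@H](C)CC/C=C(\C)CCO
F2 | step 7 | (3S,6E)-9-iodo-3,7-dimethylnon-6-en-1-yl acetate | CC(=O)OCC[C@@H](C)CC/C=C(\C)CCI
F3 | step 7 | [(3E,7S)-9-acetoxy-3,7-dimethylnon-3-en-1-yl]zinc iodide | CC(=O)OCC[C@@H](C)CC/C=C(\C)CC[Zn]I
F4 | step 3 | (1S,3R)-3,5,5-trimethyl-4-oxocyclohexyl acetate | C[C@@H]1C[C@H](OC(C)=O)CC(C)(C)C1=O
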